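**Plan**

1. Cuts (azulene numbering: C3 carbinol with isopropyl, C3a–H, C4–O, C5, C6 carbinol with CH3, C7=C8, C8a–CH3): the aryl ester C–O; then the C5–C6 bond of the seven-membered ring, with the C4 oxygen reconnected to C8, so that the ring shrinks to a five-membered oxolane (O, C4, C3a, C8a, C8); then C3–C3a (aldol); then the two Diels–Alder bonds of a cyclohexene.
2. Enabling feature: in ring C3a–C4–C5–C6–C7–C8–C8a the C7=C8 alkene is γ,δ to the oxygenated C4, and C6 carries O and CH3. This is a cyclohept-4-enone with a donor on C6, the product of a [3,3] shift of a 2-methylidene-oxolane whose C8 bears a (Z)-silyl enol ether.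
3. Forward: an enantioselective Diels–Alder reaction sets quaternary C8a; propargylation sets the C8 carbinol (a relay centre); ozonolysis of the cyclohexene and an enamine aldol contract the six-membered ring to the cyclopentane inside a cis-fused lactol, then lactone.
4. Alkyne → methyl ketone → (Z)-silyl enol ether; lactone C=O → C=CH2; the Claisen ring expansion (oxolane, five atoms → carbocycle, seven atoms) gives the hydroazulene, the C4 ketone, the C7=C8 alkene and the C6 stereocentre in one step.
5. Endgame: hydroxyl-directed reduction at C4, esterification, desilylation.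
6. Stereochemistry: C8a from the Diels–Alder catalyst; C8 (temporary) from the propargylation catalyst; C3 and C3a from reversible aldol closure onto the cis-fused lactol; C6 from enol ether geometry through a chair transition state; C4 from hydride delivery by the C3 hydroxyl.

Key step: step 9

Assumption: the antipode of each chiral catalyst in steps 2 and 3 is chosen to give the configuration drawn (both antipodes are available). Bicyclic lactones are numbered as cyclopenta[c]furans (C1 carbonyl or acetal carbon, O2, C3, C3a, C4–C6, C6a).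

**Step 1**
Reactants: 1 3-methylbut-1-yne; 2 ethene
Product: 3 2-(propan-2-yl)buta-1,3-diene
Conditions: RuCl2(=CHPh)(PCy3)(H2IMes) (second-generation Grubbs catalyst, 3 mol %), ethene (1 atm), CH2Cl2, 23 °C; solution used directly
Reagents that add atoms: none
Why: Ethene–alkyne cross enyne metathesis puts one methylidene on each alkyne carbon and gives the 2-substituted 1,3-diene; no stereocentre is formed.

**Step 2**
Reactants: 3 2-(propan-2-yl)buta-1,3-diene; 4 2-methylprop-2-enal
Product: 5 (1R)-1-methyl-4-(propan-2-yl)cyclohex-3-ene-1-carbaldehyde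
Conditions: (R)-1-(2-methylphenyl)-3,3-diphenyl-tetrahydro-1H,3H-pyrrolo[1,2-c][1,3,2]oxazaborole (10 mol %), Tf2NH (10 mol %), CH2Cl2, −78 → −40 °C
Reagents that add atoms: none
Why: A chiral oxazaborolidinium Lewis acid catalyses the Diels–Alder reaction of the α-substituted enal with the 2-substituted diene with "para" regiochemistry, and shielding of one face of the bound s-trans enal sets the quaternary C1 as R.

**Step 3**
Reactants: 5 (1R)-1-methyl-4-(propan-2-yl)cyclohex-3-ene-1-carbaldehyde; 6 4,4,5,5-tetramethyl-2-(propa-1,2-dien-1-yl)-1,3,2-dioxaborolane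
Product: 7 (1S)-1-[(1R)-1-methyl-4-(propan-2-yl)cyclohex-3-en-1-yl]but-3-yn-1-ol
Conditions: (S)-3,3′-bis(2,4,6-triisopropylphenyl)-1,1′-binaphthyl-2,2′-diyl hydrogen phosphate (10 mol %), 4 Å MS, toluene, 0 → 23 °C; aqueous work-up
Reagents that add atoms: none
Why: Chiral phosphoric acid-catalysed propargylation with the allenylboronate runs through a cyclic six-membered (SE2′) transition state, and because the two ring arms on the α-quaternary carbon are almost alike the catalyst alone sets the carbinol as S.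

**Step 4**
Reactants: 7 (1S)-1-[(1R)-1-methyl-4-(propan-2-yl)cyclohex-3-en-1-yl]but-3-yn-1-ol
Product: 9 (3S,3aR,6R,6aR)-3a-methyl-6-(propan-2-yl)-3-(prop-2-yn-1-yl)hexahydro-1H-cyclopenta[c]furan-1,6-diol (both C1 anomers), via keto lactol 8 (not isolated)
Conditions: O3, CH2Cl2, −78 °C (Sudan Red 7B end point); PPh3, −78 → 23 °C; then pyrrolidine (0.2 equiv), AcOH (0.2 equiv), 0 → 23 °C
Reagents that add atoms: ozone, [O-][O+]=O
Why: Ozonolysis cleaves the electron-rich trisubstituted alkene much faster than the terminal alkyne, the aldehyde closes onto the carbinol as lactol 8, and its pyrrolidine enamine adds to the isopropyl ketone (5-enolexo aldol); C6a and C6 are set under reversible conditions, because only the epimer with the formyl carbon cis to the carbinol oxygen re-closes to the cis-fused lactol and the isopropyl group takes the convex face with the hydroxyl endo.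

**Step 5**
Reactants: 9 bicyclic lactol
Product: 10 (3S,3aR,6R,6aR)-6-hydroxy-3a-methyl-6-(propan-2-yl)-3-(prop-2-yn-1-yl)hexahydro-1H-cyclopenta[c]furan-1-one
Conditions: TEMPO (0.1 equiv), PhI(OAc)2 (1.2 equiv), CH2Cl2, 23 °C
Reagents that add atoms: none
Why: Oxoammonium (TEMPO) oxidation converts lactols to lactones and leaves the tertiary alcohol, the alkyne and all stereocentres untouched.

**Step 6**
Reactants: 10 propargyl lactone
Product: 11 (3S,3aR,6R,6aR)-6-hydroxy-3a-methyl-3-(2-oxopropyl)-6-(propan-2-yl)hexahydro-1H-cyclopenta[c]furan-1-one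
Conditions: Ph3PAuNTf2 (2 mol %), H2O (3 equiv), 1,4-dioxane, 60 °C
Reagents that add atoms: water, O
Why: Gold-catalysed Markovnikov hydration of the terminal alkyne gives the methyl ketone under nearly neutral conditions that spare the tertiary β-hydroxy lactone.

**Step 7**
Reactants: 11 keto lactone
Product: 13 (3S,3aR,6R,6aR)-3-[(1Z)-2-{[tert-butyl(dimethyl)silyl]oxy}prop-1-en-1-yl]-3a-methyl-6-(propan-2-yl)-6-[(trimethylsilyl)oxy]hexahydro-1H-cyclopenta[c]furan-1-one, via trimethylsilyl ether 12 (not isolated)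
Conditions: (Me3Si)2NH, I2 (1 mol %), CH2Cl2, 23 °C; evaporation; then Et3N (3 equiv), TBSOTf (1.3 equiv), CH2Cl2, −78 → −40 °C
Reagents that add atoms: hexamethyldisilazane, C[Si](C)(C)N[Si](C)(C)C; tert-butyldimethylsilyl trifluoromethanesulfonate, CC(C)(C)[Si](C)(C)OS(=O)(=O)C(F)(F)F
Why: Iodine-activated disilazane silylates the hindered tertiary alcohol, and soft enolisation (silyl triflate, amine) then places the enol double bond towards the CH2 acidified by the β-acyloxy oxygen, as the Z isomer because the E isomer would hold CH3 cis to the branched C3 carbon (allylic 1,3-strain); the low temperature suppresses β-elimination of the carboxylate.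

**Step 8**
Reactants: 13 silyl enol ether lactone
Product: 14 (3S,3aR,6R,6aS)-3-[(1Z)-2-{[tert-butyl(dimethyl)silyl]oxy}prop-1-en-1-yl]-3a-methyl-1-methylidene-6-(propan-2-yl)-6-[(trimethylsilyl)oxy]hexahydro-1H-cyclopenta[c]furan
Conditions: Cp2TiMe2 (3 equiv), toluene/THF, 70 °C, dark; filtration through basic alumina
Reagents that add atoms: dimethyltitanocene, [CH3-].[CH3-].[Ti+4].[cH-]1cccc1.[cH-]1cccc1
Why: Petasis methylenation converts the lactone carbonyl (the only carbonyl left) into the exocyclic enol ether under non-acidic conditions that keep both silyl groups, and migration of the double bond into the ring is disfavoured because it would lie at the ring-fusion carbon.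

**Step 9**
Reactants: 14 2-methylidene-oxolane
Product: 16 (3R,3aR,6R,8aS)-6-{[tert-butyl(dimethyl)silyl]oxy}-3-hydroxy-6,8a-dimethyl-3-(propan-2-yl)-2,3,3a,5,6,8a-hexahydroazulen-4(1H)-one, via Claisen ketone 15 (not isolated)
Conditions: toluene, Et3N (0.1 equiv), 130 °C, sealed tube; then PPTS (0.2 equiv), MeOH, 23 °C
Reagents that add atoms: none
Why: The allyl vinyl ether of 14 (H2C=C1–O2–C3–CH=C(OTBS)CH3) undergoes a concerted thermal [3,3] (Claisen) shift in which O2–C3 breaks and the methylidene carbon bonds to the siloxy-bearing carbon, so the five-membered oxolane (O2, C1, C6a, C3a, C3) grows by two atoms into the seven-membered carbocycle of 15 with the C4 ketone and the cis C7=C8 bond in place. The closest known reaction types are the Claisen ring expansion of 2-methylidene-5-alkenyloxolanes to cyclohept-4-enones and the Claisen shift of allyl vinyl ethers that carry an alkoxy donor on the allyl terminus, which that donor accelerates. The seven-membered ring closes by C5–C6 bond formation in a chair-like six-centre transition state bridged by C6a–C3a (a bicyclo[3.2.1]-like array), which forces the C3–C3a ring bond axial and therefore gives the cis alkene. C6 is the only new stereocentre and is controlled by the Z geometry of the enol ether together with the exo position of the alkenyl group on C3 (cis to the angular methyl): the Z oxygen sits axial, syn to C3a, and ends cis to the 8a-methyl (6R), while the C3 stereocentre is erased after this relay. The step needs the [3,3] path to win over heterolysis or a [1,3] shift and over migration of the exocyclic double bond; the non-polar amine-buffered medium and the donor-accelerated concerted path favour it, and double-bond migration is blocked because it would put an alkene at ring-fusion carbon C6a. Methanolysis with PPTS then removes only the trimethylsilyl ether and frees the C3 hydroxyl of 16.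

**Step 10**
Reactants: 16 β-hydroxy ketone
Product: 17 (3R,3aS,4S,6R,8aS)-6-{[tert-butyl(dimethyl)silyl]oxy}-6,8a-dimethyl-3-(propan-2-yl)-1,2,3,3a,4,5,6,8a-octahydroazulene-3,4-diol
Conditions: Me4NBH(OAc)3 (5 equiv), MeCN/AcOH (1:1), −30 °C
Reagents that add atoms: none
Why: In this hydroxyl-directed triacetoxyborohydride reduction (Evans–Saksena) the borohydride bound to the tertiary C3 hydroxyl delivers hydride to the C4 ketone from the face of that hydroxyl, giving the 4S alcohol trans to the C3 oxygen, while the silylated C6 oxygen cannot compete.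

**Step 11**
Reactants: 17 diol; 18 4-{[tert-butyl(dimethyl)silyl]oxy}benzoic acid
Product: 19 (3R,3aS,4S,6R,8aS)-6-{[tert-butyl(dimethyl)silyl]oxy}-3-hydroxy-6,8a-dimethyl-3-(propan-2-yl)-1,2,3,3a,4,5,6,8a-octahydroazulen-4-yl 4-{[tert-butyl(dimethyl)silyl]oxy}benzoate
Conditions: EDC·HCl (1.5 equiv), DMAP (0.3 equiv), CH2Cl2, 23 °C
Reagents that add atoms: none
Why: Steglich esterification acylates the only secondary hydroxyl, and the tertiary C3 hydroxyl stays free.

**Step 12**
Reactants: 19 bis-silyl ester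
Product: 20 (3R,3aS,4S,6R,8aS)-3,6-dihydroxy-6,8a-dimethyl-3-(propan-2-yl)-1,2,3,3a,4,5,6,8a-octahydroazulen-4-yl 4-hydroxybenzoate
Conditions: TBAF (4 equiv), AcOH (4 equiv), THF, 0 → 40 °C
Reagents that add atoms: none
Why: Fluoride cleaves the aryl and the tertiary allylic Si–O bonds, and the acetic acid buffer prevents acyl migration and ionisation of the tertiary allylic alcohol.

**Compound list**

1 | 3-methylbut-1-yne | CC(C)C#C | starting material
2 | ethene | C=C | starting material
3 | 2-(propan-2-yl)buta-1,3-diene | CC(C)C(=C)C=C | intermediate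
4 | 2-methylprop-2-enal (methacrolein) | CC(=C)C=O | starting material
5 | (1R)-1-methyl-4-(propan-2-yl)cyclohex-3-ene-1-carbaldehyde | CC(C)C1=CC[C@](C)(C=O)CC1 | intermediate
6 | 4,4,5,5-tetramethyl-2-(propa-1,2-dien-1-yl)-1,3,2-dioxaborolane (allenylboronic acid pinacol ester) | C=C=CB1OC(C)(C)C(C)(C)O1 | starting material
7 | (1S)-1-[(1R)-1-methyl-4-(propan-2-yl)cyclohex-3-en-1-yl]but-3-yn-1-ol | C#CC[C@H](O)[C@@]1(C)CC=C(C(C)C)CC1 | intermediate
8 | (4R,5S)-4-methyl-4-(4-methyl-3-oxopentyl)-5-(prop-2-yn-1-yl)oxolan-2-ol (both anomers) | C#CC[C@@H]1OC(O)C[C@@]1(C)CCC(=O)C(C)C | intermediate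
9 | (3S,3aR,6R,6aR)-3a-methyl-6-(propan-2-yl)-3-(prop-2-yn-1-yl)hexahydro-1H-cyclopenta[c]furan-1,6-diol (both C1 anomers, cis-fused) | C#CC[C@@H]1OC(O)[C@@H]2[C@@]1(C)CC[C@@]2(O)C(C)C | intermediate
10 | (3S,3aR,6R,6aR)-6-hydroxy-3a-methyl-6-(propan-2-yl)-3-(prop-2-yn-1-yl)hexahydro-1H-cyclopenta[c]furan-1-one | C#CC[C@@H]1OC(=O)[C@@H]2[C@@]1(C)CC[C@@]2(O)C(C)C | intermediate
11 | (3S,3aR,6R,6aR)-6-hydroxy-3a-methyl-3-(2-oxopropyl)-6-(propan-2-yl)hexahydro-1H-cyclopenta[c]furan-1-one | CC(=O)C[C@@H]1OC(=O)[C@@H]2[C@@]1(C)CC[C@@]2(O)C(C)C | intermediate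
12 | (3S,3aR,6R,6aR)-3a-methyl-3-(2-oxopropyl)-6-(propan-2-yl)-6-[(trimethylsilyl)oxy]hexahydro-1H-cyclopenta[c]furan-1-one | CC(=O)C[C@@H]1OC(=O)[C@@H]2[C@@]1(C)CC[C@@]2(O[Si](C)(C)C)C(C)C | intermediate
13 | (3S,3aR,6R,6aR)-3-[(1Z)-2-{[tert-butyl(dimethyl)silyl]oxy}prop-1-en-1-yl]-3a-methyl-6-(propan-2-yl)-6-[(trimethylsilyl)oxy]hexahydro-1H-cyclopenta[c]furan-1-one | C/C(O[Si](C)(C)C(C)(C)C)=C/[C@@H]1OC(=O)[C@@H]2[C@@]1(C)CC[C@@]2(O[Si](C)(C)C)C(C)C | intermediate
14 | (3S,3aR,6R,6aS)-3-[(1Z)-2-{[tert-butyl(dimethyl)silyl]oxy}prop-1-en-1-yl]-3a-methyl-1-methylidene-6-(propan-2-yl)-6-[(trimethylsilyl)oxy]hexahydro-1H-cyclopenta[c]furan | C/C(O[Si](C)(C)C(C)(C)C)=C/[C@@H]1OC(=C)[C@@H]2[C@@]1(C)CC[C@@]2(O[Si](C)(C)C)C(C)C | intermediate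
15 | (3R,3aR,6R,8aS)-6-{[tert-butyl(dimethyl)silyl]oxy}-6,8a-dimethyl-3-(propan-2-yl)-3-[(trimethylsilyl)oxy]-2,3,3a,5,6,8a-hexahydroazulen-4(1H)-one | CC(C)[C@]1(O[Si](C)(C)C)CC[C@@]2(C)C=C[C@](C)(O[Si](C)(C)C(C)(C)C)CC(=O)[C@@H]12 | intermediate
16 | (3R,3aR,6R,8aS)-6-{[tert-butyl(dimethyl)silyl]oxy}-3-hydroxy-6,8a-dimethyl-3-(propan-2-yl)-2,3,3a,5,6,8a-hexahydroazulen-4(1H)-one | CC(C)[C@]1(O)CC[C@@]2(C)C=C[C@](C)(O[Si](C)(C)C(C)(C)C)CC(=O)[C@@H]12 | intermediate
17 | (3R,3aS,4S,6R,8aS)-6-{[tert-butyl(dimethyl)silyl]oxy}-6,8a-dimethyl-3-(propan-2-yl)-1,2,3,3a,4,5,6,8a-octahydroazulene-3,4-diol | CC(C)[C@]1(O)CC[C@@]2(C)C=C[C@](C)(O[Si](C)(C)C(C)(C)C)C[C@H](O)[C@@H]12 | intermediate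
18 | 4-{[tert-butyl(dimethyl)silyl]oxy}benzoic acid | CC(C)(C)[Si](C)(C)Oc1ccc(cc1)C(=O)O | starting material
19 | (3R,3aS,4S,6R,8aS)-6-{[tert-butyl(dimethyl)silyl]oxy}-3-hydroxy-6,8a-dimethyl-3-(propan-2-yl)-1,2,3,3a,4,5,6,8a-octahydroazulen-4-yl 4-{[tert-butyl(dimethyl)silyl]oxy}benzoate | CC(C)[C@]1(O)CC[C@@]2(C)C=C[C@](C)(O[Si](C)(C)C(C)(C)C)C[C@H](OC(=O)c3ccc(O[Si](C)(C)C(C)(C)C)cc3)[C@@H]12 | intermediate
20 | (3R,3aS,4S,6R,8aS)-3,6-dihydroxy-6,8a-dimethyl-3-(propan-2-yl)-1,2,3,3a,4,5,6,8a-octahydroazulen-4-yl 4-hydroxybenzoate | CC(C)[C@]1(O)CC[C@@]2(C)C=C[C@](C)(O)C[C@H](OC(=O)c3ccc(O)cc3)[C@@H]12 | target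

**Totals and risks**

Total steps: 12. Longest linear sequence: 12 (1 → 20); 18 is used as bought.

Steps most likely to fail:

1. Step 9 (key step). What may go wrong: the rigid cis-fused bicyclic enol ether may not reach the chair-like transition state, so that heterolysis of the allylic C–O bond (a [1,3] shift to a cyclopentanone, or elimination) takes over. Fallback, which expands the ring before the cyclopentane is closed, sets out from 8 and returns at 16. Step 4 is stopped after the PPh3 reduction and 8 is isolated. Oxidation (TEMPO, PhI(OAc)2) gives keto lactone F5, and gold-catalysed hydration gives diketo lactone F6. TBSOTf and Et3N convert both ketones into silyl enol ethers, giving bis(silyl enol ether) F7, and Cp2TiMe2 gives methylidene oxolane F8. The monocyclic, conformationally free oxolane should undergo the same Claisen shift to monocyclic cycloheptenone F9. Aqueous AcOH in THF hydrolyses only the side-chain enol ether, and pyrrolidinium acetate then closes the cyclopentane by enamine aldol of the ring ketone onto the isopropyl ketone, giving 16.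

2. Step 4. What may go wrong: dehydration of the aldol to the enal, or kinetic ring closure with the wrong configuration at the carbinol carbon without equilibration.

3. Step 7. What may go wrong: β-elimination of the lactone carboxylate (ring opening) during soft enolisation, or enolisation towards the methyl group. Fallback, which removes the acyloxy leaving group and makes the exocyclic enol ether by elimination instead of carbonyl methylenation, sets out from 9 and returns at 14. Wittig methylenation (Ph3P=CH2) of the lactol gives vinyl diol F1. Iodoetherification (I2, NaHCO3, MeCN) closes the oxolane as iodomethyl oxolane F2. Gold-catalysed hydration gives β-alkoxy ketone F3, which can no longer eliminate. The disilazane and then TBSOTf with Et3N give silyl enol ether F4. DBU (toluene, 80 °C) eliminates hydrogen iodide to give 14.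

**Further compounds**

F1 | step 7 | vinyl diol: ring-opened form of 9 in which the lactol carbon has become a vinyl group (other stereocentres as in 9) | C#CC[C@H](O)[C@]1(C)CC[C@@](O)(C(C)C)[C@@H]1C=C
F2 | step 7 | 1-(iodomethyl) analogue of 9 without the 1-hydroxyl (both C1 epimers) | C#CC[C@@H]1OC(CI)[C@@H]2[C@@]1(C)CC[C@@]2(O)C(C)C
F3 | step 7 | 3-(2-oxopropyl) analogue of F2 | CC(=O)C[C@@H]1OC(CI)[C@@H]2[C@@]1(C)CC[C@@]2(O)C(C)C
F4 | step 7 | (Z)-tert-butyldimethylsilyl enol ether and trimethylsilyl ether of F3 | C/C(O[Si](C)(C)C(C)(C)C)=C/[C@@H]1OC(CI)[C@@H]2[C@@]1(C)CC[C@@]2(O[Si](C)(C)C)C(C)C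
F5 | step 9 | (4R,5S)-4-methyl-4-(4-methyl-3-oxopentyl)-5-(prop-2-yn-1-yl)oxolan-2-one | C#CC[C@@H]1OC(=O)C[C@@]1(C)CCC(=O)C(C)C
F6 | step 9 | (4R,5S)-4-methyl-4-(4-methyl-3-oxopentyl)-5-(2-oxopropyl)oxolan-2-one | CC(=O)C[C@@H]1OC(=O)C[C@@]1(C)CCC(=O)C(C)C
F7 | step 9 | (4R,5S)-5-[(1Z)-2-(tert-butyldimethylsilyloxy)prop-1-en-1-yl]-4-[(2Z)-3-(tert-butyldimethylsilyloxy)-4-methylpent-2-en-1-yl]-4-methyloxolan-2-one | C/C(O[Si](C)(C)C(C)(C)C)=C/[C@@H]1OC(=O)C[C@@]1(C)C/C=C(\O[Si](C)(C)C(C)(C)C)C(C)C
F8 | step 9 | 2-methylidene-oxolane corresponding to F7 (lactone C=O replaced by C=CH2) | C/C(O[Si](C)(C)C(C)(C)C)=C/[C@@H]1OC(=C)C[C@@]1(C)C/C=C(\O[Si](C)(C)C(C)(C)C)C(C)C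
F9 | step 9 | cyclohept-4-en-1-one bearing 3-methyl and 3-(tert-butyldimethylsilyloxy), 6-methyl and the 6-[(2Z)-3-(tert-butyldimethylsilyloxy)-4-methylpent-2-en-1-yl] chain (configurations as in 16) | CC(C)/C(O[Si](C)(C)C(C)(C)C)=C/C[C@@]1(C)C=C[C@](C)(O[Si](C)(C)C(C)(C)C)CC(=O)C1
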